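The target is the centrosymmetric (meso) dimer of two 7-methyl-1,3-dihydroisobenzofuran units (numbering O2, C1, C3, C3a, C4 to C7, C7a; primes for the second half). Its central six-membered ring C3a–C4–C5–C3a'–C4'–C5' is cut at C3a–C5' and C5–C3a' (two aldol bonds, formal [3+3]) to two molecules of 6-hydroxy-7-methyl-1,3-dihydroisobenzofuran-4,5-dione.
Enabling feature: in each half C4, C5 and C6 are three contiguous oxidised carbons (ketone, carbinol, ketone), and C3a is α to C4 and, through C7a=C7, γ to the C6 carbonyl. C3a–C4 is therefore the acylation bond of an extended enolate, and C5 is a tricarbonyl centre that accepts the aldol.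
The monomer is cut at C3a–C4 to methyl 4-(2,5-dihydrofuran-3-yl)-2,3-dioxopentanoate. One base treatment should close the carbocycle of each half through C3a–C4, and the liberated hydroxy-ortho-quinone should dimerise in the same flask (four C–C bonds, three carbocycles, four stereocentres).
The dioxo ester comes from 2-(2,5-dihydrofuran-3-yl)propanoic acid by C-acylation of a phosphorus ylide and oxidative cleavage of the C=P bond; the acid comes from dihydrofuran-3(2H)-one by enol triflate formation and cross-coupling with a propanoate zinc enolate.
Order of ring formation: oxygen heterocycle (bought), then the two carbocycles (C3a–C4 and C3a'–C4'), then the central ring.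

Key step: step 6

Remark: the stereodescriptors of the target describe the centrosymmetric, achiral cage, so only relative configuration has to be controlled.

Step 1
Reactants: 1 dihydrofuran-3(2H)-one
Product: 3 2,5-dihydrofuran-3-yl trifluoromethanesulfonate, via sodium 2,5-dihydrofuran-3-olate 2 (not isolated)
Conditions: NaN(SiMe3)2, THF, −78 °C; then PhNTf2, −78 °C to rt
Reagents that add atoms: N-phenylbis(trifluoromethanesulfonimide), O=S(=O)(N(c1ccccc1)S(=O)(=O)C(F)(F)F)C(F)(F)F
Why: Enol triflate formation: the amide base should remove a proton from C4, the α-CH2 remote from the ring oxygen (the kinetically preferred site in α-alkoxy ketones), and O-sulfonylation of the enolate fixes the double bond where the carbocycle is fused later.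

Step 2
Reactants: 3 2,5-dihydrofuran-3-yl trifluoromethanesulfonate; 4 tert-butyl 2-bromopropanoate (racemic)
Product: 6 tert-butyl 2-(2,5-dihydrofuran-3-yl)propanoate (racemic), via bromo(1-tert-butoxy-1-oxopropan-2-yl)zinc 5 (not isolated)
Conditions: Zn dust (Me3SiCl-activated), THF, rt; then 3, Pd(PPh3)4 (5 mol%), LiCl, THF, 50 °C
Reagents that add atoms: none
Why: Negishi-type cross-coupling of a Reformatsky zinc ester enolate with an alkenyl triflate under zerovalent palladium catalysis joins the propanoate α-carbon to the ring sp2 carbon under nearly neutral conditions, so the ring double bond should stay in place; the new stereocentre forms as a racemate and is erased by enolisation in step 6.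

Step 3
Reactants: 6 tert-butyl 2-(2,5-dihydrofuran-3-yl)propanoate
Product: 7 2-(2,5-dihydrofuran-3-yl)propanoic acid (racemic)
Conditions: CF3CO2H, CH2Cl2, 0 °C to rt
Reagents that add atoms: none
Why: Acidolysis of the tert-butyl ester (loss of the tert-butyl group as 2-methylpropene) frees the acid without base, so the β,γ-double bond is not drawn into conjugation and the allylic ether is untouched.

Step 4
Reactants: 7 2-(2,5-dihydrofuran-3-yl)propanoic acid; 8 methyl 2-(triphenyl-λ5-phosphanylidene)acetate
Product: 9 methyl 4-(2,5-dihydrofuran-3-yl)-3-oxo-2-(triphenyl-λ5-phosphanylidene)pentanoate (racemic)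
Conditions: EDC (N-ethyl-N'-(3-dimethylaminopropyl)carbodiimide), DMAP (cat.), CH2Cl2, 0 °C to rt
Reagents that add atoms: none
Why: Carbodiimide-mediated C-acylation of the stabilised phosphorus ylide by the acid (the standard acyl ylide entry to vicinal tricarbonyls) installs the two remaining carbonyl carbons in masked form; the α-stereocentre stays racemic and is of no consequence.

Step 5
Reactants: 9 methyl 4-(2,5-dihydrofuran-3-yl)-3-oxo-2-(triphenyl-λ5-phosphanylidene)pentanoate
Product: 10 methyl 4-(2,5-dihydrofuran-3-yl)-2,3-dioxopentanoate (racemic; handled anhydrous, expected to rest as its conjugated C3 enol)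
Conditions: dimethyldioxirane (2 equiv, acetone), CH2Cl2, −78 °C; evaporation, azeotropic drying with toluene
Reagents that add atoms: dimethyldioxirane, CC1(C)OO1
Why: Oxidative cleavage of the C=P bond of an acyl ylide by dimethyldioxirane is an established route to α,β-dioxo esters, and the ylide carbon is far more nucleophilic than the trisubstituted ring alkene, which two allylic C–O bonds deactivate, so two equivalents at −78 °C should leave the alkene intact.

Step 6
Reactants: 10 methyl 4-(2,5-dihydrofuran-3-yl)-2,3-dioxopentanoate (two molecules)
Product: 15 meso cage dimer (target), via potassium dienolate 11 (not isolated), via potassium quinone-olate 12 (not isolated), via hydroxy-ortho-quinone 13 (not isolated), via open aldol adduct 14 (not isolated)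
Conditions: KOt-Bu (1.05 equiv), THF, −20 to 40 °C, Ar; then AcOH (1.1 equiv), MeCN–H2O, rt
Reagents that add atoms: none
Why: Proposed new method: the base removes the enol proton of 10 to give the extended enolate 11 of a 1,2-diketone, whose γ-carbon (the ring CH, future C3a) attacks the oxalyl-type ester carbon (future C4) in a vinylogous Dieckmann condensation, and loss of methoxide followed by deprotonation gives the salt 12 of the vinylogous acid 13; on acidification two molecules of 13 should join by two aldol additions, C3a of one to the central C5 carbonyl of the other (open adduct 14) and then the reverse, which is the formal [3+3] dimerisation that this type of fully substituted hydroxy-ortho-quinone is known to undergo when it is generated by oxidation of its pyrogallol. The closest known reaction types for the ring closure are the Lacey–Dieckmann C-acylation of a stabilised enolate by an ester and the Claisen ring closures of extended (toluate-type) anions; what is new is the vinylogous use on an α,β-dioxo ester to make a cyclic vicinal tricarbonyl. Each carbocycle closes in a 6-(enolendo)-exo-trig mode, and the central six-membered ring closes by an intermolecular aldol addition followed by a 6-(enolendo)-exo-trig aldol addition. The four stereocentres (C3a and C5 of each half) arise in the dimerisation: within a half the two new bonds must lie on the same face because the one-carbon C4 bridge spans them, and between the halves the head-to-tail approach related by an inversion centre gives the chair-shaped central ring of the meso compound, which the reversibility of the aldol steps and the lower strain of this cage compared with the boat-shaped C2 isomer should favour; 15 is achiral, so no absolute control is needed. The step needs C-acylation at the ester carbon and not aldol addition to the neighbouring ketone, which would be a disfavoured and reversible 5-(enolendo)-exo-trig closure while the loss of methoxide and formation of the stabilised anion of 12 is irreversible, and it needs attack through the ring CH and not through an OCH2 carbon, which the position of the double bond in 10 and the stoichiometric base in an aprotic solvent (no proton shuttle to move the dienolate) should secure.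

Compound list
1 | dihydrofuran-3(2H)-one (tetrahydrofuran-3-one) | O=C1COCC1 | starting material
2 | sodium 2,5-dihydrofuran-3-olate (not isolated) | [Na+].[O-]C1=CCOC1 | intermediate
3 | 2,5-dihydrofuran-3-yl trifluoromethanesulfonate | O=S(=O)(OC1=CCOC1)C(F)(F)F | intermediate
4 | tert-butyl 2-bromopropanoate (racemic) | CC(Br)C(=O)OC(C)(C)C | starting material
5 | bromo(1-tert-butoxy-1-oxopropan-2-yl)zinc, Reformatsky reagent (not isolated) | CC([Zn]Br)C(=O)OC(C)(C)C | intermediate
6 | tert-butyl 2-(2,5-dihydrofuran-3-yl)propanoate (racemic) | CC(C1=CCOC1)C(=O)OC(C)(C)C | intermediate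
7 | 2-(2,5-dihydrofuran-3-yl)propanoic acid (racemic) | CC(C1=CCOC1)C(=O)O | intermediate
8 | methyl 2-(triphenyl-λ5-phosphanylidene)acetate | COC(=O)C=P(c1ccccc1)(c1ccccc1)c1ccccc1 | starting material
9 | methyl 4-(2,5-dihydrofuran-3-yl)-3-oxo-2-(triphenyl-λ5-phosphanylidene)pentanoate (racemic) | COC(=O)C(=P(c1ccccc1)(c1ccccc1)c1ccccc1)C(=O)C(C)C1=CCOC1 | intermediate
10 | methyl 4-(2,5-dihydrofuran-3-yl)-2,3-dioxopentanoate (racemic; tricarbonyl form drawn, rests as C3 enol) | COC(=O)C(=O)C(=O)C(C)C1=CCOC1 | intermediate
11 | potassium dienolate of 10, O– and CH3 cis, dicarbonyl chain and ring cis (not isolated) | [K+].[O-]/C(C(=O)C(=O)OC)=C(\C)C1=CCOC1 | intermediate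
12 | potassium 7-methyl-4,5-dioxo-1,3,4,5-tetrahydroisobenzofuran-6-olate (not isolated) | [K+].CC1=C([O-])C(=O)C(=O)C2=C1COC2 | intermediate
13 | 6-hydroxy-7-methyl-1,3-dihydroisobenzofuran-4,5-dione (not isolated) | CC1=C(O)C(=O)C(=O)C2=C1COC2 | intermediate
14 | open aldol adduct: C3a of a 7-methyl-1,3-dihydroisobenzofuran-4,5,6-trione bonded to C5' of a 5'-hydroxy-7'-methyl-3',3a'-dihydroisobenzofuran-4',6'-dione; racemic, relative configuration as in 15, C3a' epimerisable (not isolated) | CC1=C2COC[C@@]2(C(=O)C(=O)C1=O)[C@]1(O)C(=O)C(C)=C2COCC2C1=O | intermediate
15 | meso cage dimer (dibefurin): two 5-hydroxy-7-methyl-1,3-dihydroisobenzofuran-4,6-dione units joined C3a–C5' and C5–C3a', halves related by an inversion centre, central ring in the chair form | CC1=C2COC[C@]23C(=O)[C@](O)(C1=O)[C@@]12COCC1=C(C)C(=O)[C@]3(O)C2=O | target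

Total step count: 6. Longest linear sequence: 6 steps (1 to 15).

Steps most likely to fail

Step 6 (proposed new method). The doubly stabilised dienolate may be too weak a nucleophile for the ester, may be diverted by reversible addition to the neighbouring ketone or by proton transfer, or the tricarbonyl may be cleaved by base before C-acylation. The fallback makes the same C3a–C4 bond by known pericyclic chemistry and sets out from acid 7. Oxalyl chloride (cat. DMF, CH2Cl2) gives 2-(2,5-dihydrofuran-3-yl)propanoyl chloride F1. Slow addition of Et3N in the presence of commercial ethoxyethyne generates methyl(2,5-dihydrofuran-3-yl)ketene F2, which should be trapped by [2+2] cycloaddition as 4-(2,5-dihydrofuran-3-yl)-3-ethoxy-4-methylcyclobut-2-en-1-one F3. Heating in toluene (80 to 110 °C) should bring about 4π ring opening, 6π ring closure (C3a–C4) and tautomerisation, the pericyclic sequence of the Danheiser benzannulation, to give 6-ethoxy-7-methyl-1,3-dihydroisobenzofuran-4-ol F4. Ortho-oxidation with 2-iodoxybenzoic acid (DMF, rt; only C5 is free) should give 6-ethoxy-7-methyl-1,3-dihydroisobenzofuran-4,5-dione F5. Mild aqueous acid hydrolysis of this vinylogous ester (dilute HCl, THF, rt) sets free quinone 13, where the fallback comes back to the route; 13 then dimerises to 15 as in the second half of step 6, the part of that step that has direct precedent.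

Step 5. Epoxidation of the ring alkene by the dioxirane may compete with C=P cleavage, or the tricarbonyl may be lost as its hydrate and cleaved during isolation. The fallback avoids electrophilic oxygen transfer in the presence of the alkene and sets out from acid 7. 1,1'-Carbonyldiimidazole gives 1-[2-(2,5-dihydrofuran-3-yl)propanoyl]-1H-imidazole F6. Claisen condensation with the lithium enolate of methyl acetate (2 equiv, THF, −78 °C) gives methyl 4-(2,5-dihydrofuran-3-yl)-3-oxopentanoate F7. Enolate hydroxylation with 2-(phenylsulfonyl)-3-phenyloxaziridine, which does not epoxidise alkenes, gives methyl 4-(2,5-dihydrofuran-3-yl)-2-hydroxy-3-oxopentanoate F8. Dess–Martin periodinane should oxidise the secondary alcohol to tricarbonyl 10, where the fallback rejoins the route.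

Step 2. Oxidative addition or transmetalation may be slow, or the double bond may migrate into conjugation with the ester. The fallback reverses the polarity of the coupling and sets out from triflate 3. Miyaura borylation (B2pin2, PdCl2(dppf), KOAc, dioxane, 80 °C) gives 2-(2,5-dihydrofuran-3-yl)-4,4,5,5-tetramethyl-1,3,2-dioxaborolane F9. Nickel-catalysed Suzuki-type coupling of F9 with α-bromo ester 4 (Ni(PPh3)4, K3PO4, toluene, 80 °C) should give ester 6, where the fallback rejoins the route.

Further compounds
F1 | step 6 | 2-(2,5-dihydrofuran-3-yl)propanoyl chloride (racemic) | CC(C1=CCOC1)C(Cl)=O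
F2 | step 6 | methyl(2,5-dihydrofuran-3-yl)ketene (2-(2,5-dihydrofuran-3-yl)prop-1-en-1-one) | CC(=C=O)C1=CCOC1
F3 | step 6 | 4-(2,5-dihydrofuran-3-yl)-3-ethoxy-4-methylcyclobut-2-en-1-one (racemic) | CCOC1=CC(=O)C1(C)C1=CCOC1
F4 | step 6 | 6-ethoxy-7-methyl-1,3-dihydroisobenzofuran-4-ol | CCOc1cc(O)c2COCc2c1C
F5 | step 6 | 6-ethoxy-7-methyl-1,3-dihydroisobenzofuran-4,5-dione | CCOC1=C(C)C2=C(COC2)C(=O)C1=O
F6 | step 5 | 1-[2-(2,5-dihydrofuran-3-yl)propanoyl]-1H-imidazole (racemic) | CC(C1=CCOC1)C(=O)n1ccnc1
F7 | step 5 | methyl 4-(2,5-dihydrofuran-3-yl)-3-oxopentanoate (racemic) | COC(=O)CC(=O)C(C)C1=CCOC1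
F8 | step 5 | methyl 4-(2,5-dihydrofuran-3-yl)-2-hydroxy-3-oxopentanoate (mixture of diastereomers) | COC(=O)C(O)C(=O)C(C)C1=CCOC1
F9 | step 2 | 2-(2,5-dihydrofuran-3-yl)-4,4,5,5-tetramethyl-1,3,2-dioxaborolane | CC1(C)OB(OC1(C)C)C1=CCOC1
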